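**Plan**

1. Numbering (drimane-type): ring A = C1–C5 and C10 with the gem-dimethyl carbon C4; ring B = C5–C10 with CHMe at C8 and the quaternary C9, which carries the benzylic carbon C11.
2. Retrosynthesis: quinone ← tetramethoxyarene; a helper carbonyl is placed at C6; the C8 methyl is cut (cuprate); then C5=C10 and C7–C8 are cut together, opening both rings to an acyclic alkynyl β-keto aldehyde, itself cut into a β-keto ester, a benzylic bromide and an alkynyl iodide.
3. Enabling feature: C6 and C7 are the only atoms between the ring-fusion alkene carbon C5 and C8, so C5–C6–C7 maps onto a 1-propynyl group, and C10 and C8 are 1,3-related on C9 and can both be carbonyl carbons. Alkyne–carbonyl metathesis converts C10=O plus C5≡C6 into C5=C10 plus C6=O, which activates C7 for aldol condensation with C8=O.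
4. Forward: the chain is joined by dianion alkylation, C9 is set, rings A and B close in one pot, then the C8 methyl is added, the C6 oxygen is removed and the quinone is unmasked.
5. Stereochemistry: C9 from an auxiliary-controlled (L-valine tert-butyl ester enamine) benzylation; C8 from conjugate addition of methyl to the flat dienone anti to the arylmethyl group on C9.

Key step: step 12

Assumption: the face selectivity of the lithiated L-valine tert-butyl ester enamine is taken to depend on the donor additive, so that either enantiomer is within reach; the additive that gives the 2S ester 19 is used (the D-valine ester is the alternative).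

**Step 1**
Reactants: 1 2,2-dimethylpent-4-enal
Product: 2 1,1-dibromo-3,3-dimethylhexa-1,5-diene
Conditions: CBr4, PPh3, CH2Cl2, 0 °C
Reagents that add atoms: tetrabromomethane, BrC(Br)(Br)Br
Why: Corey–Fuchs dibromo-olefination (first stage): the neopentyl aldehyde has no α-hydrogen and reacts with the ylide Ph3P=CBr2 formed in the flask, while the isolated terminal alkene is inert.

**Step 2**
Reactants: 2 1,1-dibromo-3,3-dimethylhexa-1,5-diene
Product: 4 4,4-dimethylhept-1-en-5-yne, via lithium acetylide 3 (not isolated)
Conditions: n-BuLi (2.1 equiv), THF, −78 → 0 °C; then CH3I, 0 °C → rt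
Reagents that add atoms: iodomethane, CI
Why: Second stage of the Corey–Fuchs reaction: bromine–lithium exchange and rearrangement give the lithium acetylide, which is C-methylated, so that the 1-propynyl group (future C5, C6, C7) sits on the gem-dimethyl carbon C4.

**Step 3**
Reactants: 4 4,4-dimethylhept-1-en-5-yne
Product: 6 3,3-dimethylhex-4-yn-1-ol, via ozonide 5 (not isolated)
Conditions: O3, CH2Cl2, −78 °C (Sudan red indicator end point); then NaBH4, MeOH, −78 °C → rt
Reagents that add atoms: ozone, [O-][O+]=O
Why: Ozonolysis with reductive work-up: ozone adds to the terminal alkene far faster than to the dialkyl alkyne, and NaBH4 reduces the ozonide to the primary alcohol, the terminal carbon leaving as methanol.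

**Step 4**
Reactants: 6 3,3-dimethylhex-4-yn-1-ol
Product: 7 6-iodo-4,4-dimethylhex-2-yne
Conditions: PPh3, I2, imidazole, CH2Cl2, 0 °C → rt
Reagents that add atoms: iodine, II
Why: Appel iodination: the primary alcohol is displaced by iodide (SN2) through the alkoxyphosphonium salt under neutral conditions that leave the alkyne untouched.

**Step 5**
Reactants: 8 ethyl 2-methyl-3-oxobutanoate; 7 6-iodo-4,4-dimethylhex-2-yne
Product: 10 ethyl 2,7,7-trimethyl-3-oxodec-8-ynoate (racemic at C2), via dianion 9 (not isolated)
Conditions: NaH, THF, 0 °C; n-BuLi, 0 °C; then 7, 0 °C → rt; aq. NH4Cl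
Reagents that add atoms: none
Why: γ-Alkylation of a β-keto ester dianion: the more basic terminal carbanion attacks the unhindered primary iodide, which joins C1 to C2 and completes the carbon chain from C7 to the ester carbon (future C8).

**Step 6**
Reactants: 11 1,2,4,5-tetramethoxybenzene
Product: 13 (2,3,5,6-tetramethoxyphenyl)methanol, via aryllithium 12 (not isolated)
Conditions: n-BuLi, THF, 0 °C → rt; (CH2O)n, 0 °C → rt; H2O
Reagents that add atoms: formaldehyde (as paraformaldehyde), C=O
Why: Directed ortho-lithiation at the position flanked by two methoxy groups and trapping with formaldehyde give the benzylic alcohol in which both ortho positions are blocked by methoxy groups.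

**Step 7**
Reactants: 13 (2,3,5,6-tetramethoxyphenyl)methanol
Product: 14 3-(bromomethyl)-1,2,4,5-tetramethoxybenzene
Conditions: PBr3, Et2O, 0 °C; used without storage
Reagents that add atoms: phosphorus tribromide, BrP(Br)Br
Why: Bromination of an electron-rich benzylic alcohol with PBr3 by displacement on the phosphite ester.

**Step 8**
Reactants: 10 ethyl 2,7,7-trimethyl-3-oxodec-8-ynoate; 15 tert-butyl L-valinate
Product: 16 ethyl (2Z)-3-{[(2S)-1-tert-butoxy-3-methyl-1-oxobutan-2-yl]amino}-2,7,7-trimethyldec-2-en-8-ynoate
Conditions: BF3·OEt2 (cat.), benzene, reflux, Dean–Stark trap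
Reagents that add atoms: none
Why: Condensation of the ketone with the primary amine gives the hydrogen-bonded (Z)-enamino ester (vinylogous carbamate), which erases the labile C2 centre of 10 and attaches the chiral auxiliary.

**Step 9**
Reactants: 16 the enamino ester; 14 3-(bromomethyl)-1,2,4,5-tetramethoxybenzene
Product: 19 ethyl (2S)-2,7,7-trimethyl-3-oxo-2-[(2,3,5,6-tetramethoxyphenyl)methyl]dec-8-ynoate, via lithio-enamine 17 (not isolated), via alkylated imine 18 (not isolated)
Conditions: LiN(iPr)2, toluene, −78 °C; donor additive (HMPA or THF, see assumption); 14, −78 → −40 °C; then 1 M HCl, rt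
Reagents that add atoms: none
Why: Auxiliary-controlled alkylation of a chelated lithio-enamine: lithium is held by the nitrogen and the valine ester carbonyl, the isopropyl group shields one face, and C-benzylation on the open face sets the quaternary centre C9 (2S), after which mild acid hydrolysis of the imine returns the β-keto ester and the auxiliary.

**Step 10**
Reactants: 19 the quaternary β-keto ester
Product: 20 (2R)-2,7,7-trimethyl-2-[(2,3,5,6-tetramethoxyphenyl)methyl]dec-8-yne-1,3-diol (C3 epimers)
Conditions: LiAlH4, THF, 0 °C → rt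
Reagents that add atoms: none
Why: Hydride reduction of both ketone and ester to the 1,3-diol (the ester cannot be reduced alone beside the ketone), with the dialkyl alkyne, the arene and the quaternary centre untouched.

**Step 11**
Reactants: 20 the diol
Product: 21 (2R)-2,7,7-trimethyl-3-oxo-2-[(2,3,5,6-tetramethoxyphenyl)methyl]dec-8-ynal
Conditions: Dess–Martin periodinane, CH2Cl2, 0 °C → rt; used directly
Reagents that add atoms: none
Why: Dess–Martin oxidation of both alcohols under neutral conditions gives the 2,2-disubstituted β-keto aldehyde, which cannot enolize towards C9 and is therefore configurationally stable, and is taken on at once because it is sensitive to nucleophilic deformylation.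

**Step 12**
Reactants: 21 the alkynyl β-keto aldehyde
Product: 24 (4R)-4,8,8-trimethyl-4-[(2,3,5,6-tetramethoxyphenyl)methyl]-5,6,7,8-tetrahydronaphthalen-1(4H)-one, via enone aldehyde 22 (not isolated), via aldol adduct 23 (not isolated)
Conditions: AgSbF6 (10 mol %), CF3SO3H (10 mol %), ClCH2CH2Cl (0.01 M), 60 °C
Reagents that add atoms: none
Why: Proposed new method: the acid activates the C10 ketone, the alkyne adds to it through C5 while the carbonyl oxygen closes onto C6 (formal [2+2] cycloaddition to an oxetene), and ring opening of the oxetene gives the C5=C10 double bond with the oxygen moved to C6 (enone aldehyde 22), so that the alkyne serves as a regio-defined enol of a C6 methyl ketone; the same acid then enolizes the new acetyl group towards C7, which condenses with the C8 aldehyde through aldol 23 to the cross-conjugated dienone 24. The closest known reaction types are the acid- or silver-catalysed intramolecular alkyne–ketone metathesis that gives 2-acylcycloalkenes and the acid-catalysed intramolecular aldol condensation of a methyl ketone with a non-enolizable aldehyde; new are their union in one pot and the use of a dialkyl alkyne between two quaternary carbons. Ring A closes in the 6-exo-trig mode at the carbonyl carbon, with C6 of the alkyne left outside the ring, and ring B closes in the 6-(enolendo)-exo-trig mode. No stereocentre is formed, and C9, which bears no hydrogen and cannot enolize, is carried through unchanged. The step needs the alkyne to react with the ketone and not the aldehyde, and through C5 and not C6: only the C5–C10 bond gives a six-membered ring (the alternatives are seven- and eight-membered), and the gem-dimethyl group at C4 favours this closure. Friedel–Crafts attack of the arene on either activated carbonyl is shut off because both ortho positions carry methoxy groups and the free para position cannot reach.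

**Step 13**
Reactants: 24 the dienone
Product: 25 (3S,4R)-3,4,8,8-tetramethyl-4-[(2,3,5,6-tetramethoxyphenyl)methyl]-3,4,5,6,7,8-hexahydronaphthalen-1(2H)-one
Conditions: Me2CuLi (from CH3Li and CuI), Et2O, −40 → 0 °C; aq. NH4Cl
Reagents that add atoms: lithium dimethylcuprate (Me2CuLi), [Li+].C[Cu-]C
Why: Conjugate addition of a lithium dialkylcuprate to the less substituted enone of the cross-conjugated dienone (C8 is a CH terminus, C10 is fully substituted and inert): methyl should enter the flat ring B from the face opposite to the larger arylmethyl group on the neighbouring quaternary C9 and thus end up cis to the C9 methyl group (8S in the numbering above).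

**Step 14**
Reactants: 25 the enone
Product: 26 1,2,4,5-tetramethoxy-3-{[(1R,2S)-1,2,5,5-tetramethyl-1,2,3,4,5,6,7,8-octahydronaphthalen-1-yl]methyl}benzene
Conditions: LiAlH4, AlCl3 (1:3), Et2O, 0 °C → reflux
Reagents that add atoms: none
Why: Mixed-hydride (chloroalane) deoxygenation of an α,β-unsaturated ketone: 1,2-reduction and Lewis-acid ionization give the C6–C5–C10 allyl cation, and hydride is delivered to the less hindered secondary terminus C6, which keeps the tetrasubstituted C5=C10 double bond and removes the helper oxygen.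

**Step 15**
Reactants: 26 the tetramethoxyarene
Product: 27 2,5-dimethoxy-3-{[(1R,2S)-1,2,5,5-tetramethyl-1,2,3,4,5,6,7,8-octahydronaphthalen-1-yl]methyl}cyclohexa-2,5-diene-1,4-dione
Conditions: (NH4)2Ce(NO3)6, MeCN–H2O, 0 °C
Reagents that add atoms: water, O
Why: Oxidative demethylation of a 1,2,4,5-tetramethoxyarene to the 2,5-dimethoxy-1,4-benzoquinone: the arene is oxidized at a much lower potential than the hindered tetrasubstituted alkene, and the two possible para pairs give the same quinone by symmetry.

**Step 16**
Reactants: 27 the dimethoxyquinone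
Product: 28 2-hydroxy-5-methoxy-3-{[(1R,2S)-1,2,5,5-tetramethyl-1,2,3,4,5,6,7,8-octahydronaphthalen-1-yl]methyl}cyclohexa-2,5-diene-1,4-dione (target)
Conditions: KOH, MeOH–H2O, rt; then 1 M HCl
Reagents that add atoms: potassium hydroxide, [K+].[OH-]
Why: Addition–elimination hydrolysis of a vinylogous ester: hydroxide should replace the methoxy group next to the bulky alkyl substituent, which is twisted out of conjugation and therefore the more electrophilic one, and the hydroxyquinone anion formed resists further attack until acidification.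

**Compound list**

1 | 2,2-dimethylpent-4-enal | C=CCC(C)(C)C=O | starting material
2 | 1,1-dibromo-3,3-dimethylhexa-1,5-diene | C=CCC(C)(C)C=C(Br)Br | intermediate
3 | (3,3-dimethylhex-5-en-1-yn-1-yl)lithium | [Li]C#CC(C)(C)CC=C | intermediate
4 | 4,4-dimethylhept-1-en-5-yne | C=CCC(C)(C)C#CC | intermediate
5 | 3-(2,2-dimethylpent-3-yn-1-yl)-1,2,4-trioxolane | CC#CC(C)(C)CC1OCOO1 | intermediate
6 | 3,3-dimethylhex-4-yn-1-ol | CC#CC(C)(C)CCO | intermediate
7 | 6-iodo-4,4-dimethylhex-2-yne | CC#CC(C)(C)CCI | intermediate
8 | ethyl 2-methyl-3-oxobutanoate | CCOC(=O)C(C)C(C)=O | starting material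
9 | lithium sodium 1-ethoxy-2-methylbuta-1,3-diene-1,3-diolate | [Li+].[Na+].CCOC([O-])=C(C)C(=C)[O-] | intermediate
10 | ethyl 2,7,7-trimethyl-3-oxodec-8-ynoate (racemic at C2) | CCOC(=O)C(C)C(=O)CCCC(C)(C)C#CC | intermediate
11 | 1,2,4,5-tetramethoxybenzene | COc1cc(OC)c(OC)cc1OC | starting material
12 | (2,3,5,6-tetramethoxyphenyl)lithium | [Li]c1c(OC)c(OC)cc(OC)c1OC | intermediate
13 | (2,3,5,6-tetramethoxyphenyl)methanol | COc1cc(OC)c(OC)c(CO)c1OC | intermediate
14 | 3-(bromomethyl)-1,2,4,5-tetramethoxybenzene | COc1cc(OC)c(OC)c(CBr)c1OC | intermediate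
15 | tert-butyl L-valinate | CC(C)[C@H](N)C(=O)OC(C)(C)C | starting material
16 | ethyl (2Z)-3-{[(2S)-1-tert-butoxy-3-methyl-1-oxobutan-2-yl]amino}-2,7,7-trimethyldec-2-en-8-ynoate | CCOC(=O)/C(C)=C(\N[C@@H](C(C)C)C(=O)OC(C)(C)C)CCCC(C)(C)C#CC | intermediate
17 | N-lithio derivative of 16 | CCOC(=O)/C(C)=C(\N([Li])[C@@H](C(C)C)C(=O)OC(C)(C)C)CCCC(C)(C)C#CC | intermediate
18 | ethyl (2S)-3-{[(2S)-1-tert-butoxy-3-methyl-1-oxobutan-2-yl]imino}-2,7,7-trimethyl-2-[(2,3,5,6-tetramethoxyphenyl)methyl]dec-8-ynoate | COc1cc(OC)c(OC)c(C[C@@](C(=O)OCC)(C)C(=N[C@@H](C(C)C)C(=O)OC(C)(C)C)CCCC(C)(C)C#CC)c1OC | intermediate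
19 | ethyl (2S)-2,7,7-trimethyl-3-oxo-2-[(2,3,5,6-tetramethoxyphenyl)methyl]dec-8-ynoate | COc1cc(OC)c(OC)c(C[C@@](C(=O)OCC)(C)C(=O)CCCC(C)(C)C#CC)c1OC | intermediate
20 | (2R)-2,7,7-trimethyl-2-[(2,3,5,6-tetramethoxyphenyl)methyl]dec-8-yne-1,3-diol (C3 epimers) | COc1cc(OC)c(OC)c(C[C@@](CO)(C)C(O)CCCC(C)(C)C#CC)c1OC | intermediate
21 | (2R)-2,7,7-trimethyl-3-oxo-2-[(2,3,5,6-tetramethoxyphenyl)methyl]dec-8-ynal | COc1cc(OC)c(OC)c(C[C@@](C=O)(C)C(=O)CCCC(C)(C)C#CC)c1OC | intermediate
22 | (2S)-2-(2-acetyl-3,3-dimethylcyclohex-1-en-1-yl)-2-methyl-3-(2,3,5,6-tetramethoxyphenyl)propanal | COc1cc(OC)c(OC)c(C[C@@](C=O)(C)C2=C(C(C)=O)C(C)(C)CCC2)c1OC | intermediate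
23 | (4S)-3-hydroxy-4,8,8-trimethyl-4-[(2,3,5,6-tetramethoxyphenyl)methyl]-3,4,5,6,7,8-hexahydronaphthalen-1(2H)-one (C3 epimers) | COc1cc(OC)c(OC)c(C[C@@]2(C)C3=C(C(=O)CC2O)C(C)(C)CCC3)c1OC | intermediate
24 | (4R)-4,8,8-trimethyl-4-[(2,3,5,6-tetramethoxyphenyl)methyl]-5,6,7,8-tetrahydronaphthalen-1(4H)-one | COc1cc(OC)c(OC)c(C[C@@]2(C)C3=C(C(=O)C=C2)C(C)(C)CCC3)c1OC | intermediate
25 | (3S,4R)-3,4,8,8-tetramethyl-4-[(2,3,5,6-tetramethoxyphenyl)methyl]-3,4,5,6,7,8-hexahydronaphthalen-1(2H)-one | COc1cc(OC)c(OC)c(C[C@@]2(C)C3=C(C(=O)C[C@@H]2C)C(C)(C)CCC3)c1OC | intermediate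
26 | 1,2,4,5-tetramethoxy-3-{[(1R,2S)-1,2,5,5-tetramethyl-1,2,3,4,5,6,7,8-octahydronaphthalen-1-yl]methyl}benzene | COc1cc(OC)c(OC)c(C[C@@]2(C)C3=C(CC[C@@H]2C)C(C)(C)CCC3)c1OC | intermediate
27 | 2,5-dimethoxy-3-{[(1R,2S)-1,2,5,5-tetramethyl-1,2,3,4,5,6,7,8-octahydronaphthalen-1-yl]methyl}cyclohexa-2,5-diene-1,4-dione | COC1=CC(=O)C(OC)=C(C[C@@]2(C)C3=C(CC[C@@H]2C)C(C)(C)CCC3)C1=O | intermediate
28 | 2-hydroxy-5-methoxy-3-{[(1R,2S)-1,2,5,5-tetramethyl-1,2,3,4,5,6,7,8-octahydronaphthalen-1-yl]methyl}cyclohexa-2,5-diene-1,4-dione | COC1=CC(=O)C(O)=C(C[C@@]2(C)C3=C(CC[C@@H]2C)C(C)(C)CCC3)C1=O | target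

**Step count**

Total step count: 16. Longest linear sequence: 14 steps (steps 1–5 and 8–16).

**Steps most likely to fail**

Step 12. The alkyne–ketone metathesis may stall because both bonding carbons are flanked by quaternary carbons. Conia-ene-type closure of the ketone enol onto the alkyne may compete. The dienone, once formed, may undergo an acid-induced 1,2-shift of the arylmethyl group with aromatization. The fallback sets out from 19 and comes back at 24, passing through 22 as an isolated compound. SmI2 with HMPA and t-BuOH in THF reduces the ketone of 19 to the ketyl, which closes ring A onto the alkyne (6-exo-dig) to give ethyl (2S)-2-(2-ethylidene-1-hydroxy-3,3-dimethylcyclohexyl)-2-methyl-3-(2,3,5,6-tetramethoxyphenyl)propanoate F1. Pyridinium chlorochromate (C5H5NH)[CrO3Cl] then effects the oxidative 1,3-transposition of the tertiary allylic alcohol (Babler–Dauben) to ethyl (2S)-2-(2-acetyl-3,3-dimethylcyclohex-1-en-1-yl)-2-methyl-3-(2,3,5,6-tetramethoxyphenyl)propanoate F2. LiAlH4 reduces ester and ketone to (2S)-2-[2-(1-hydroxyethyl)-3,3-dimethylcyclohex-1-en-1-yl]-2-methyl-3-(2,3,5,6-tetramethoxyphenyl)propan-1-ol F3. Dess–Martin periodinane gives 22, and KOH in MeOH closes ring B by aldol condensation to 24.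

Step 13. Facial discrimination between the methyl and the arylmethyl group on C9 may be poor. Electron transfer from the cuprate to the dienone, with loss of the benzylic group and aromatization, may also compete. The fallback sets out from 24 and comes back at 25 and replaces substrate control by catalyst control: copper-catalysed asymmetric conjugate addition with Cu(OTf)2, a chiral phosphoramidite ligand and Me3Al in Et2O at −30 °C, the ligand enantiomer being chosen to reinforce the face anti to the arylmethyl group (no new compound, F0).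

Step 14. Hydride may be delivered to C10 as well as C6, giving double-bond isomers; over-reduction or Lewis-acid cleavage of the aryl methyl ethers may also occur. The fallback sets out from 25 and comes back at 26 without passing through an allyl cation. Ethane-1,2-dithiol and BF3·OEt2 in AcOH convert the ketone into (3'S,4'R)-3',4',8',8'-tetramethyl-4'-[(2,3,5,6-tetramethoxyphenyl)methyl]-3',4',5',6',7',8'-hexahydro-2'H-spiro[1,3-dithiolane-2,1'-naphthalene] F4. Desulfurization with Raney nickel (Ni) in EtOH at reflux gives 26 with the double bond in place.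

**Further compounds**

F1 | step 12 | ethyl (2S)-2-(2-ethylidene-1-hydroxy-3,3-dimethylcyclohexyl)-2-methyl-3-(2,3,5,6-tetramethoxyphenyl)propanoate | COc1cc(OC)c(OC)c(C[C@@](C(=O)OCC)(C)C2(O)CCCC(C)(C)C2=CC)c1OC
F2 | step 12 | ethyl (2S)-2-(2-acetyl-3,3-dimethylcyclohex-1-en-1-yl)-2-methyl-3-(2,3,5,6-tetramethoxyphenyl)propanoate | COc1cc(OC)c(OC)c(C[C@@](C(=O)OCC)(C)C2=C(C(C)=O)C(C)(C)CCC2)c1OC
F3 | step 12 | (2S)-2-[2-(1-hydroxyethyl)-3,3-dimethylcyclohex-1-en-1-yl]-2-methyl-3-(2,3,5,6-tetramethoxyphenyl)propan-1-ol | COc1cc(OC)c(OC)c(C[C@@](CO)(C)C2=C(C(C)O)C(C)(C)CCC2)c1OC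
F0 | step 13 | none | none
F4 | step 14 | (3'S,4'R)-3',4',8',8'-tetramethyl-4'-[(2,3,5,6-tetramethoxyphenyl)methyl]-3',4',5',6',7',8'-hexahydro-2'H-spiro[1,3-dithiolane-2,1'-naphthalene] | COc1cc(OC)c(OC)c(C[C@@]2(C)C3=C(C4(SCCS4)C[C@@H]2C)C(C)(C)CCC3)c1OC
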